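Ring B is disconnected across its two opposite bonds, C5–C10 (ring fusion) and C7–C8 (drimane numbering). This leaves C8–C9–C10 as a ketone (C9=O) that is nucleophilic at both α-carbons and C5–C6–C7 as an (E)-enal, joined only through the C1–C4 chain of ring A. In one amine-catalysed operation the acyclic keto enal closes ring A by iminium Michael addition (C10 to C5) and ring B by aldol condensation (C8 to C7), giving the trans-fused bicyclic enone. The step exploits the C9 carbon flanked by both new bonds and the quaternary C4, which leaves the enal without γ-hydrogens. The C9 ketone later carries C11 and the arene.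

Key step: step 6

Remarks: Decalin carbons are numbered as in drimanes (C4 gem-dimethyl, C5/C10 ring fusion, C8 methyl-bearing, C9 alkylidene carbon, C11 benzylic CH); primed numbers refer to the arene (C1′ bears C11). Sulfate monoesters are written as free acids, as in the target; they would be handled as sodium salts. Compounds 16 and 21 are expected as epimer mixtures at centres that become sp2 in step 13, so these centres are left open.

Step 1
Reactants: 1 3-pentanone
Product: 2 3-pentanone N,N-dimethylhydrazone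
Conditions: Me2NNH2, AcOH (cat.), EtOH, reflux
Reagents that add atoms: N,N-dimethylhydrazine, CN(C)N
Why: Hydrazone condensation masks the ketone and prepares a cleanly mono-alkylating azaenolate.

Step 2
Reactants: 3 isobutyronitrile; 4 1,3-dibromopropane
Product: 6 5-bromo-2,2-dimethylpentanenitrile, via lithiated isobutyronitrile 5 (not isolated)
Conditions: LiN(iPr)2, THF, −78 °C; inverse addition to 4 (3 equiv), −78 °C to rt
Reagents that add atoms: none
Why: Nitrile-anion alkylation (SN2) should build the quaternary C4 with its gem-dimethyl group, the excess dihalide suppressing double alkylation.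

Step 3
Reactants: 2 3-pentanone N,N-dimethylhydrazone; 6 5-bromo-2,2-dimethylpentanenitrile
Product: 8 7-(2,2-dimethylhydrazinylidene)-2,2,6-trimethylnonanenitrile, via lithium azaenolate 7 (not isolated)
Conditions: LiN(iPr)2, THF, 0 °C; then 6, −78 °C to rt; neutral work-up
Reagents that add atoms: none
Why: Hydrazone azaenolate alkylation at the primary bromide should form the C10–C1 bond; the new centre is racemic and is enolised again in step 6.

Step 4
Reactants: 8 7-(2,2-dimethylhydrazinylidene)-2,2,6-trimethylnonanenitrile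
Product: 10 2,2,6-trimethyl-7-oxononanal, via hydrazone aldehyde 9 (not isolated)
Conditions: i-Bu2AlH, toluene, −78 °C; then 1 M aq HCl–pentane, rt
Reagents that add atoms: water, O
Why: Half-reduction of the hindered nitrile should stop at the N-aluminoimine while the hydrazone shields the ketone, and acid hydrolysis then frees both carbonyl groups.

Step 5
Reactants: 10 2,2,6-trimethyl-7-oxononanal
Product: 11 (E)-4,4,8-trimethyl-9-oxoundec-2-enal
Conditions: Ph3P=CHCHO, toluene, 90 °C
Reagents that add atoms: (triphenylphosphoranylidene)acetaldehyde, O=CC=P(c1ccccc1)(c1ccccc1)c1ccccc1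
Why: Wittig olefination with a stabilised ylide should react only at the aldehyde, not the ketone, and give the E-enal.

Step 6
Reactants: 11 (E)-4,4,8-trimethyl-9-oxoundec-2-enal
Product: 13 (4aS,8aS)-2,5,5,8a-tetramethyl-4a,5,6,7,8,8a-hexahydronaphthalen-1(4H)-one, via keto aldehyde Michael adduct 12 (not isolated)
Conditions: (S)-α,α-diphenylprolinol trimethylsilyl ether (20 mol %), PhCO2H (20 mol %), toluene, 40 °C; then TsOH·H2O (10 mol %), 70 °C, same flask
Reagents that add atoms: none
Why: Proposed new method: the amine and the enal form an E-iminium ion, the acid-promoted enol on the more substituted side of the ketone adds through C10 to C5, and the aldehyde iminium regenerated from the resulting enamine is attacked by the remaining C8=C9 enol, after which loss of the amine gives the C7=C8 enone. The closest known reactions are the amine-catalysed Michael/aldol-condensation annulation of β-keto esters with enals and iminium-catalysed intramolecular Michael additions, and what is new is an unactivated α-branched dialkyl ketone as the donor. Ring A closes by a 6-(enolexo)-exo-trig Michael addition and ring B by a 6-(enolendo)-exo-trig aldol (Mannich-type) closure. C5 is set by the catalyst, whose diphenyl(silyloxy)methyl group covers one face of the s-trans E-iminium so that C10 adds to the open face (5S), and C10 is set by the chair transition state of ring A, in which the enol carbon C9 and the C6 chain are pseudo-equatorial and the C10 methyl is pseudo-axial, which gives the trans relation (10S). The step needs reaction through the C10 enol and not the C8 enol, which ring size secures (the C8 enol could only close an eight-membered ring), and it needs the enal to stay an acceptor, which the quaternary C4 secures by removing all γ-hydrogens.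

Step 7
Reactants: 13 (4aS,8aS)-2,5,5,8a-tetramethyl-4a,5,6,7,8,8a-hexahydronaphthalen-1(4H)-one
Product: 14 (2S,4aS,8aS)-2,5,5,8a-tetramethyloctahydronaphthalen-1(2H)-one
Conditions: H2 (1 atm), Pd/C, EtOAc, rt
Reagents that add atoms: none
Why: Heterogeneous syn hydrogenation should deliver hydrogen to the α face of C7=C8, opposite the axial C10 methyl, placing the C8 methyl β (8S) under neutral, non-epimerising conditions.

Step 8
Reactants: 14 (2S,4aS,8aS)-2,5,5,8a-tetramethyloctahydronaphthalen-1(2H)-one
Product: 15 (1S,2S,4aS,8aS)-2,5,5,8a-tetramethyloctahydro-2H-spiro[naphthalene-1,2'-oxirane]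
Conditions: Me3SI, n-BuLi, THF, 0 °C; then 14, 0 °C to rt
Reagents that add atoms: trimethylsulfonium iodide, C[S+](C)C.[I-]
Why: Corey–Chaykovsky epoxidation should add CH2 to the hindered carbonyl from the open α face, and C8 should hold because its only α-hydrogen is equatorial and poorly aligned for enolisation.

Step 9
Reactants: 15 (1S,2S,4aS,8aS)-2,5,5,8a-tetramethyloctahydro-2H-spiro[naphthalene-1,2'-oxirane]
Product: 16 (2S,4aS,8aS)-2,5,5,8a-tetramethyldecahydronaphthalene-1-carbaldehyde
Conditions: BF3·OEt2 (0.2 equiv), CH2Cl2, −78 °C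
Reagents that add atoms: none
Why: Meinwald rearrangement (epoxide opening at the tertiary C9 with 1,2-hydride shift) should give the C11 aldehyde, whose C9 configuration is of no consequence.

Step 10
Reactants: 17 2-methoxybenzene-1,4-diol
Product: 18 2-methoxy-1,4-bis(methoxymethoxy)benzene
Conditions: MOMCl, i-Pr2NEt, CH2Cl2, 0 °C to rt
Reagents that add atoms: chloromethyl methyl ether, COCCl
Why: Acetal protection of both hydroquinone oxygens (later O2′ and O5′) leaves the future free phenol oxygen (O4′) distinguished as its methyl ether.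

Step 11
Reactants: 18 2-methoxy-1,4-bis(methoxymethoxy)benzene
Product: 19 1-bromo-4-methoxy-2,5-bis(methoxymethoxy)benzene
Conditions: NBS, MeCN, 0 °C
Reagents that add atoms: N-bromosuccinimide, O=C1CCC(=O)N1Br
Why: Electrophilic aromatic bromination should occur para to the methoxy group and ortho to one acetal oxygen, the only unhindered position activated by two oxygens.

Step 12
Reactants: 19 1-bromo-4-methoxy-2,5-bis(methoxymethoxy)benzene; 16 (2S,4aS,8aS)-2,5,5,8a-tetramethyldecahydronaphthalene-1-carbaldehyde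
Product: 21 [4-methoxy-2,5-bis(methoxymethoxy)phenyl][(2S,4aS,8aS)-2,5,5,8a-tetramethyldecahydronaphthalen-1-yl]methanol, via aryllithium 20 (not isolated)
Conditions: n-BuLi, THF, −78 °C; then 16, −78 to 0 °C; H2O
Reagents that add atoms: none
Why: Bromine–lithium exchange and 1,2-addition of the aryllithium to the aldehyde should form the C11–C1′ bond, the carbinol configuration being irrelevant.

Step 13
Reactants: 21 [4-methoxy-2,5-bis(methoxymethoxy)phenyl][(2S,4aS,8aS)-2,5,5,8a-tetramethyldecahydronaphthalen-1-yl]methanol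
Product: 22 1-{(E)-[(2S,4aS,8aS)-2,5,5,8a-tetramethyloctahydronaphthalen-1(2H)-ylidene]methyl}-4-methoxy-2,5-bis(methoxymethoxy)benzene
Conditions: PPTS (10 mol %), 4 Å MS, toluene, 60 °C
Reagents that add atoms: none
Why: Acid-catalysed E1 dehydration through the ortho,para-dioxygenated benzylic cation should lose the C9 proton, and the E alkene is favoured because it keeps the arene away from the quaternary C10.

Step 14
Reactants: 22 1-{(E)-[(2S,4aS,8aS)-2,5,5,8a-tetramethyloctahydronaphthalen-1(2H)-ylidene]methyl}-4-methoxy-2,5-bis(methoxymethoxy)benzene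
Product: 24 6-methoxy-2,5-bis(methoxymethoxy)-3-{(E)-[(2S,4aS,8aS)-2,5,5,8a-tetramethyloctahydronaphthalen-1(2H)-ylidene]methyl}benzaldehyde, via ortho-lithiated arene 23 (not isolated)
Conditions: n-BuLi, TMEDA, THF, 0 °C; then DMF, −78 °C to rt; H2O
Reagents that add atoms: N,N-dimethylformamide, CN(C)C=O
Why: Directed ortho-metalation should occur at C3′, the only position flanked by two directing oxygens, and formylation with DMF installs the aldehyde.

Step 15
Reactants: 24 6-methoxy-2,5-bis(methoxymethoxy)-3-{(E)-[(2S,4aS,8aS)-2,5,5,8a-tetramethyloctahydronaphthalen-1(2H)-ylidene]methyl}benzaldehyde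
Product: 25 2,5-dihydroxy-6-methoxy-3-{(E)-[(2S,4aS,8aS)-2,5,5,8a-tetramethyloctahydronaphthalen-1(2H)-ylidene]methyl}benzaldehyde
Conditions: 0.3 M HCl in MeOH, rt, under argon
Reagents that add atoms: none
Why: Acid-catalysed acetal exchange with methanol should remove both methoxymethyl groups while the methyl ether, the aldehyde and the alkene persist.

Step 16
Reactants: 25 2,5-dihydroxy-6-methoxy-3-{(E)-[(2S,4aS,8aS)-2,5,5,8a-tetramethyloctahydronaphthalen-1(2H)-ylidene]methyl}benzaldehyde
Product: 26 6-methoxy-2,5-bis(sulfooxy)-3-{(E)-[(2S,4aS,8aS)-2,5,5,8a-tetramethyloctahydronaphthalen-1(2H)-ylidene]methyl}benzaldehyde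
Conditions: SO3·pyridine (6 equiv), pyridine, 50 °C; then aq NaHCO3
Reagents that add atoms: sulfur trioxide–pyridine complex, O=S(=O)([O-])[n+]1ccccc1
Why: O-Sulfation with a sulfur trioxide–amine complex should take place at the two free phenols only, the third oxygen being blocked as its methyl ether.

Step 17
Reactants: 26 6-methoxy-2,5-bis(sulfooxy)-3-{(E)-[(2S,4aS,8aS)-2,5,5,8a-tetramethyloctahydronaphthalen-1(2H)-ylidene]methyl}benzaldehyde
Product: 27 6-hydroxy-2,5-bis(sulfooxy)-3-{(E)-[(2S,4aS,8aS)-2,5,5,8a-tetramethyloctahydronaphthalen-1(2H)-ylidene]methyl}benzaldehyde (CNP0309628.1)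
Conditions: NaSEt (4 equiv), DMF, 90 °C; then aq HCl to pH 3, reversed-phase desalting
Reagents that add atoms: none
Why: SN2 O-demethylation by thiolate should cleave the one methyl ether, activated by the ortho formyl group, while aryl sulfate monoester anions are inert to thiolate.

Compound list
1 | 3-pentanone | CCC(=O)CC | starting material
2 | 3-pentanone N,N-dimethylhydrazone | CCC(CC)=NN(C)C | intermediate
3 | isobutyronitrile | CC(C)C#N | starting material
4 | 1,3-dibromopropane | BrCCCBr | starting material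
5 | lithiated isobutyronitrile (N-lithio ketenimine form) | CC(C)=C=N[Li] | intermediate
6 | 5-bromo-2,2-dimethylpentanenitrile | CC(C)(CCCBr)C#N | intermediate
7 | lithium azaenolate of 2 | CC=C(CC)N([Li])N(C)C | intermediate
8 | 7-(2,2-dimethylhydrazinylidene)-2,2,6-trimethylnonanenitrile (racemic) | CCC(=NN(C)C)C(C)CCCC(C)(C)C#N | intermediate
9 | 7-(2,2-dimethylhydrazinylidene)-2,2,6-trimethylnonanal (racemic) | CCC(=NN(C)C)C(C)CCCC(C)(C)C=O | intermediate
10 | 2,2,6-trimethyl-7-oxononanal (racemic) | CCC(=O)C(C)CCCC(C)(C)C=O | intermediate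
11 | (E)-4,4,8-trimethyl-9-oxoundec-2-enal (racemic at C8) | CCC(=O)C(C)CCCC(C)(C)/C=C/C=O | intermediate
12 | 2-[(1S,2S)-2,6,6-trimethyl-2-propanoylcyclohexyl]acetaldehyde | CCC(=O)[C@@]1(C)CCCC(C)(C)[C@@H]1CC=O | intermediate
13 | (4aS,8aS)-2,5,5,8a-tetramethyl-4a,5,6,7,8,8a-hexahydronaphthalen-1(4H)-one | CC1=CC[C@H]2C(C)(C)CCC[C@]2(C)C1=O | intermediate
14 | (2S,4aS,8aS)-2,5,5,8a-tetramethyloctahydronaphthalen-1(2H)-one (2-methyl β, axial) | C[C@H]1CC[C@H]2C(C)(C)CCC[C@]2(C)C1=O | intermediate
15 | (1S,2S,4aS,8aS)-2,5,5,8a-tetramethyloctahydro-2H-spiro[naphthalene-1,2'-oxirane] (epoxide oxygen β) | C[C@H]1CC[C@H]2C(C)(C)CCC[C@]2(C)[C@]13CO3 | intermediate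
16 | (2S,4aS,8aS)-2,5,5,8a-tetramethyldecahydronaphthalene-1-carbaldehyde (C1 epimers) | C[C@H]1CC[C@H]2C(C)(C)CCC[C@]2(C)C1C=O | intermediate
17 | 2-methoxybenzene-1,4-diol | COc1cc(O)ccc1O | starting material
18 | 2-methoxy-1,4-bis(methoxymethoxy)benzene | COCOc1ccc(OCOC)c(OC)c1 | intermediate
19 | 1-bromo-4-methoxy-2,5-bis(methoxymethoxy)benzene | Brc1cc(OCOC)c(OC)cc1OCOC | intermediate
20 | [4-methoxy-2,5-bis(methoxymethoxy)phenyl]lithium | [Li]c1cc(OCOC)c(OC)cc1OCOC | intermediate
21 | [4-methoxy-2,5-bis(methoxymethoxy)phenyl][(2S,4aS,8aS)-2,5,5,8a-tetramethyldecahydronaphthalen-1-yl]methanol (epimers at carbinol carbon and C1) | C[C@H]1CC[C@H]2C(C)(C)CCC[C@]2(C)C1C(O)c1cc(OCOC)c(OC)cc1OCOC | intermediate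
22 | 1-{(E)-[(2S,4aS,8aS)-2,5,5,8a-tetramethyloctahydronaphthalen-1(2H)-ylidene]methyl}-4-methoxy-2,5-bis(methoxymethoxy)benzene | C[C@H]1CC[C@H]2C(C)(C)CCC[C@]2(C)/C1=C/c1cc(OCOC)c(OC)cc1OCOC | intermediate
23 | 3-lithio derivative of 22 (lithium between the methoxy and methoxymethoxy groups) | C[C@H]1CC[C@H]2C(C)(C)CCC[C@]2(C)/C1=C/c1cc(OCOC)c(OC)c([Li])c1OCOC | intermediate
24 | 6-methoxy-2,5-bis(methoxymethoxy)-3-{(E)-[(2S,4aS,8aS)-2,5,5,8a-tetramethyloctahydronaphthalen-1(2H)-ylidene]methyl}benzaldehyde | C[C@H]1CC[C@H]2C(C)(C)CCC[C@]2(C)/C1=C/c1cc(OCOC)c(OC)c(C=O)c1OCOC | intermediate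
25 | 2,5-dihydroxy-6-methoxy-3-{(E)-[(2S,4aS,8aS)-2,5,5,8a-tetramethyloctahydronaphthalen-1(2H)-ylidene]methyl}benzaldehyde | C[C@H]1CC[C@H]2C(C)(C)CCC[C@]2(C)/C1=C/c1cc(O)c(OC)c(C=O)c1O | intermediate
26 | 6-methoxy-2,5-bis(sulfooxy)-3-{(E)-[(2S,4aS,8aS)-2,5,5,8a-tetramethyloctahydronaphthalen-1(2H)-ylidene]methyl}benzaldehyde | C[C@H]1CC[C@H]2C(C)(C)CCC[C@]2(C)/C1=C/c1cc(OS(=O)(=O)O)c(OC)c(C=O)c1OS(=O)(=O)O | intermediate
27 | 6-hydroxy-2,5-bis(sulfooxy)-3-{(E)-[(2S,4aS,8aS)-2,5,5,8a-tetramethyloctahydronaphthalen-1(2H)-ylidene]methyl}benzaldehyde (CNP0309628.1) | C[C@H]1CC[C@H]2C(C)(C)CCC[C@]2(C)/C1=C/c1cc(OS(=O)(=O)O)c(O)c(C=O)c1OS(=O)(=O)O | target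

Total step count: 17. Longest linear sequence: 14 steps (steps 1, 3–9 and 12–17).

Steps most likely to fail

1. Step 6 (proposed new method). The unactivated ketone may enolise too slowly to add to the hindered β-carbon, or facial and trans selectivity may erode. Fallback, from 11 back to 13: the ketone of 11 is converted into its more substituted trimethylsilyl enol ether, (2E)-4,4,8-trimethyl-9-[(trimethylsilyl)oxy]undeca-2,8-dienal F1 (Me3SiCl, NaI, Et3N, MeCN; the enal has no enolisable hydrogen). F1 is cyclised by the known organocatalytic Mukaiyama–Michael addition of silyl enol ethers to iminium-activated enals (same (S)-prolinol silyl ether, 2,4-dinitrobenzoic acid, CH2Cl2–i-PrOH–H2O, −20 °C) to give 12, which is isolated this time. Ring B is then closed separately by acid-catalysed aldol condensation (TsOH·H2O, benzene, reflux with water removal) to reach 13.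

2. Step 17. Hot thiolate may cause loss of a sulfate group or competing attack at the aldehyde. Fallback, from 25 back to 27: both phenols of 25 are sulfated in protected form with 2,2,2-trichloroethyl chlorosulfate (Et3N, DMAP, THF) to give 6-methoxy-3-{(E)-[(2S,4aS,8aS)-2,5,5,8a-tetramethyloctahydronaphthalen-1(2H)-ylidene]methyl}-2,5-bis{[(2,2,2-trichloroethoxy)sulfonyl]oxy}benzaldehyde F2. The methyl ether ortho to the formyl group is then cleaved by chelation-directed BCl3 (CH2Cl2, −78 °C) to give the 6-hydroxy bis(trichloroethyl sulfate) F3. Zn dust and HCO2NH4 in MeOH remove both trichloroethyl groups to give 27.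

3. Step 8. The basic ylide may enolise the hindered ketone instead of adding, with epimerisation at C8. Fallback, from 14 back to 16: non-basic methylenation with Cp2TiMe2 (toluene, 70 °C) gives (2S,4aS,8aS)-2,5,5,8a-tetramethyl-1-methylidenedecahydronaphthalene F4. Hydroboration from the open α face (BH3·SMe2, THF; then NaOH, H2O2) gives [(1S,2S,4aS,8aS)-2,5,5,8a-tetramethyldecahydronaphthalen-1-yl]methanol F5. Oxidation with Dess–Martin periodinane (CH2Cl2, rt) gives 16 as its 1S epimer.

Further compounds
F1 | step 6 | (2E)-4,4,8-trimethyl-9-[(trimethylsilyl)oxy]undeca-2,8-dienal | CCC(O[Si](C)(C)C)=C(C)CCCC(C)(C)/C=C/C=O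
F2 | step 17 | 6-methoxy-3-{(E)-[(2S,4aS,8aS)-2,5,5,8a-tetramethyloctahydronaphthalen-1(2H)-ylidene]methyl}-2,5-bis{[(2,2,2-trichloroethoxy)sulfonyl]oxy}benzaldehyde | C[C@H]1CC[C@H]2C(C)(C)CCC[C@]2(C)/C1=C/c1cc(OS(=O)(=O)OCC(Cl)(Cl)Cl)c(OC)c(C=O)c1OS(=O)(=O)OCC(Cl)(Cl)Cl
F3 | step 17 | 6-hydroxy-3-{(E)-[(2S,4aS,8aS)-2,5,5,8a-tetramethyloctahydronaphthalen-1(2H)-ylidene]methyl}-2,5-bis{[(2,2,2-trichloroethoxy)sulfonyl]oxy}benzaldehyde | C[C@H]1CC[C@H]2C(C)(C)CCC[C@]2(C)/C1=C/c1cc(OS(=O)(=O)OCC(Cl)(Cl)Cl)c(O)c(C=O)c1OS(=O)(=O)OCC(Cl)(Cl)Cl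
F4 | step 8 | (2S,4aS,8aS)-2,5,5,8a-tetramethyl-1-methylidenedecahydronaphthalene | C[C@H]1CC[C@H]2C(C)(C)CCC[C@]2(C)C1=C
F5 | step 8 | [(1S,2S,4aS,8aS)-2,5,5,8a-tetramethyldecahydronaphthalen-1-yl]methanol | C[C@H]1CC[C@H]2C(C)(C)CCC[C@]2(C)[C@H]1CO
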